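**Retrosynthetic overview**
- Enabling feature: the α-methylene-γ-butyrolactone ring (O–C12(=O)–C11(=C13H2)–C7–C6) shares the C6–C7 bond with the ten-membered carbocycle and carries its exocyclic methylene on C11 next to C7. C7=C11=C13 can therefore be a terminal allene, C6–O an aldehyde and C12 carbon monoxide.
- Key disconnection: (2+2+1) hetero-Pauson–Khand macrocyclisation of the acyclic allenyl enal 26 with CO, forming C6–C7 and C11–C12 (and O–C12) in one operation.
- 26 comes from aldehyde 11 (C1–C3, C7–C11, C14; C8 by asymmetric propargylation, (Z)-C1=C10 by directed carbomagnesiation) and vinyl iodide 16 (C4–C6, C15) by Nozaki–Hiyama–Kishi coupling at C3–C4, CBS reduction (C3), Shi epoxidation (C1, C10) and Crabbé homologation (allene).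
- Ring order: epoxide first (step 14), then carbocycle and lactone together (step 18); endgame: C8 desilylation, angeloylation, PMB removal.

Key step: step 18

Remark: germacrane numbering of the target is used for all compounds (C1–C10 ring carbons, C11–C13 lactone carbons, C14 the methyl on C10, C15 the CH2O carbon on C4); in this numbering the target is 1R,3S,6R,7R,8R,10S with a ring-cis C4=C5 bond and a cis C1–C10 epoxide.

**Step 1**
Reactants: 1 3-(trimethylsilyl)prop-2-ynal; 2 allenylboronic acid pinacol ester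
Product: 3 (R)-1-(trimethylsilyl)hexa-1,5-diyn-3-ol
Conditions: (R)-TRIP [(R)-3,3'-bis(2,4,6-triisopropylphenyl)-1,1'-binaphthyl-2,2'-diyl hydrogen phosphate] (5 mol%), 4 Å MS, toluene, −20 °C; aqueous work-up
Reagents that add atoms: none
Why: Chiral-phosphoric-acid-catalysed asymmetric propargylation (SE2' addition of the allenylboronate through a six-membered chair transition state) should give the homopropargylic alcohol, the (R)-acid shielding one face of the activated ynal so that C8 is set as R.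

**Step 2**
Reactants: 3 (R)-1-(trimethylsilyl)hexa-1,5-diyn-3-ol
Product: 4 (R)-3-(tert-butyldimethylsilyloxy)-1-(trimethylsilyl)hexa-1,5-diyne
Conditions: TBSCl, imidazole, DMF, rt
Reagents that add atoms: tert-butyldimethylsilyl chloride, CC(C)(C)[Si](C)(C)Cl
Why: Standard silylation protects the C8 hydroxyl so that it cannot direct the later carbometalation; no stereocentre is touched.

**Step 3**
Reactants: 4 (R)-3-(tert-butyldimethylsilyloxy)-1-(trimethylsilyl)hexa-1,5-diyne; 5 oxirane
Product: 7 (R)-6-(tert-butyldimethylsilyloxy)-8-(trimethylsilyl)octa-3,7-diyn-1-ol, via lithium acetylide 6 (not isolated)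
Conditions: n-BuLi, THF, −78 °C; BF3·OEt2, then 5, −78 °C; aq NH4Cl
Reagents that add atoms: none
Why: BF3-promoted opening of an epoxide by a lithium acetylide (only the free terminal alkyne is deprotonated) should give the homopropargylic primary alcohol carrying C2 and C3; no new stereocentre.

**Step 4**
Reactants: 7 (R)-6-(tert-butyldimethylsilyloxy)-8-(trimethylsilyl)octa-3,7-diyn-1-ol
Product: 9 (3Z,6R)-6-(tert-butyldimethylsilyloxy)-4-methyl-8-(trimethylsilyl)oct-3-en-7-yn-1-ol, via alkenylmagnesium alkoxide 8 (not isolated)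
Conditions: Fe(acac)3 (20 mol%), MeMgBr (5 equiv), THF, −78 → 0 °C; aq NH4Cl
Reagents that add atoms: methylmagnesium bromide, C[Mg]Br
Why: Alkoxide-directed iron-catalysed syn-carbomagnesiation of a homopropargylic alcohol should deliver methyl to the distal alkyne carbon (C10) and magnesium to the proximal one (C1), so protonation gives the (Z)-trisubstituted alkene (C2 and C9 cis); the silyl ether at C8 does not direct and the silylalkyne is left alone.

**Step 5**
Reactants: 9 (3Z,6R)-6-(tert-butyldimethylsilyloxy)-4-methyl-8-(trimethylsilyl)oct-3-en-7-yn-1-ol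
Product: 10 (3Z,6R)-6-(tert-butyldimethylsilyloxy)-4-methyloct-3-en-7-yn-1-ol
Conditions: K2CO3 (cat.), MeOH, rt
Reagents that add atoms: none
Why: Base-catalysed methanolysis of the alkynyl C–Si bond frees the terminal alkyne needed for the later Crabbé homologation while both silyl ethers and the alkene geometry stay intact.

**Step 6**
Reactants: 10 (3Z,6R)-6-(tert-butyldimethylsilyloxy)-4-methyloct-3-en-7-yn-1-ol
Product: 11 (3Z,6R)-6-(tert-butyldimethylsilyloxy)-4-methyloct-3-en-7-ynal
Conditions: Dess–Martin periodinane, NaHCO3, CH2Cl2, 0 °C; used directly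
Reagents that add atoms: none
Why: Buffered Dess–Martin oxidation gives the β,γ-unsaturated aldehyde (C3) without base, so the alkene should neither migrate into conjugation nor isomerise.

**Step 7**
Reactants: 12 but-2-yne-1,4-diol
Product: 13 4-(4-methoxybenzyloxy)but-2-yn-1-ol
Conditions: NaH (0.5 equiv), PMBCl, Bu4NI (cat.), THF, 0 °C → rt (diol in excess)
Reagents that add atoms: 4-methoxybenzyl chloride, COc1ccc(CCl)cc1
Why: Williamson monoetherification of the symmetrical diol (used in excess) differentiates the future C15 oxygen (PMB) from the future C6 oxygen.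

**Step 8**
Reactants: 13 4-(4-methoxybenzyloxy)but-2-yn-1-ol
Product: 15 (Z)-3-iodo-4-(4-methoxybenzyloxy)but-2-en-1-ol, via cyclic alkenylalanate 14 (not isolated)
Conditions: NaAlH2(OCH2CH2OCH3)2, THF, 0 °C; EtOAc; I2, −78 → 0 °C
Reagents that add atoms: iodine, II
Why: Hydroxyl-directed trans-hydroalumination of the propargylic alcohol puts aluminium on the carbon remote from the free hydroxyl (C4) and iodinolysis with retention gives the (Z)-iodide, which fixes the later C4=C5 geometry (C3 and C6 cis, C15 trans to C6).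

**Step 9**
Reactants: 15 (Z)-3-iodo-4-(4-methoxybenzyloxy)but-2-en-1-ol
Product: 16 (Z)-triethyl{[3-iodo-4-(4-methoxybenzyloxy)but-2-en-1-yl]oxy}silane
Conditions: TESCl, imidazole, CH2Cl2, 0 °C
Reagents that add atoms: chlorotriethylsilane, CC[Si](Cl)(CC)CC
Why: Silylation masks the C6 hydroxyl with a group that can later be removed in the presence of the secondary TBS ether.

**Step 10**
Reactants: 11 (3Z,6R)-6-(tert-butyldimethylsilyloxy)-4-methyloct-3-en-7-ynal; 16 (Z)-triethyl{[3-iodo-4-(4-methoxybenzyloxy)but-2-en-1-yl]oxy}silane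
Product: 18 (2Z,6Z,9R)-9-(tert-butyldimethylsilyloxy)-3-[(4-methoxybenzyloxy)methyl]-7-methyl-1-(triethylsilyloxy)undeca-2,6-dien-10-yn-4-ol (both C4 epimers; C4 of this name is C3 of the target), via alkenylchromium species 17 (not isolated)
Conditions: CrCl2 (4 equiv), NiCl2 (2 mol%), DMSO, rt
Reagents that add atoms: none
Why: Nozaki–Hiyama–Kishi coupling (nickel-catalysed activation of the iodide, transfer to divalent chromium, addition to the aldehyde) joins C3 to C4 under non-basic conditions with retention of the alkenyl geometry; C3 is formed without control and is corrected in steps 11 and 12.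

**Step 11**
Reactants: 18 (2Z,6Z,9R)-9-(tert-butyldimethylsilyloxy)-3-[(4-methoxybenzyloxy)methyl]-7-methyl-1-(triethylsilyloxy)undeca-2,6-dien-10-yn-4-ol
Product: 19 (2Z,6Z,9R)-9-(tert-butyldimethylsilyloxy)-3-[(4-methoxybenzyloxy)methyl]-7-methyl-1-(triethylsilyloxy)undeca-2,6-dien-10-yn-4-one
Conditions: Dess–Martin periodinane, NaHCO3, CH2Cl2, 0 °C
Reagents that add atoms: none
Why: Dess–Martin oxidation converges both C3 epimers on one enone under neutral conditions that should leave the skipped alkene and the (Z)-enone geometry untouched.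

**Step 12**
Reactants: 19 (2Z,6Z,9R)-9-(tert-butyldimethylsilyloxy)-3-[(4-methoxybenzyloxy)methyl]-7-methyl-1-(triethylsilyloxy)undeca-2,6-dien-10-yn-4-one
Product: 20 (2Z,4S,6Z,9R)-9-(tert-butyldimethylsilyloxy)-3-[(4-methoxybenzyloxy)methyl]-7-methyl-1-(triethylsilyloxy)undeca-2,6-dien-10-yn-4-ol
Conditions: (R)-2-methyl-CBS-oxazaborolidine (0.3 equiv), catecholborane, toluene, −78 °C
Reagents that add atoms: none
Why: Corey–Bakshi–Shibata reduction with the α-branched alkenyl group as the large and the CH2 group as the small substituent should give the 3S alcohol (the (R)-catalyst gives the sense opposite to the (S)-catalyst/acetophenone → (R)-alcohol case); catecholborane at −78 °C does not hydroborate the alkyne or the alkenes.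

**Step 13**
Reactants: 20 (2Z,4S,6Z,9R)-9-(tert-butyldimethylsilyloxy)-3-[(4-methoxybenzyloxy)methyl]-7-methyl-1-(triethylsilyloxy)undeca-2,6-dien-10-yn-4-ol
Product: 21 (2Z,4S,6Z,9R)-9-(tert-butyldimethylsilyloxy)-3-[(4-methoxybenzyloxy)methyl]-7-methyl-1-(triethylsilyloxy)undeca-2,6-dien-10-yn-4-yl acetate
Conditions: Ac2O, pyridine, DMAP (cat.), CH2Cl2, 0 °C
Reagents that add atoms: acetic anhydride, CC(=O)OC(C)=O
Why: Acylation installs the C3 acetate of the target with retention at C3; every later step before the key step is non-basic enough to keep it.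

**Step 14**
Reactants: 21 (2Z,4S,6Z,9R)-9-(tert-butyldimethylsilyloxy)-3-[(4-methoxybenzyloxy)methyl]-7-methyl-1-(triethylsilyloxy)undeca-2,6-dien-10-yn-4-yl acetate
Product: 22 (2Z,4S,6R,7S,9R)-9-(tert-butyldimethylsilyloxy)-6,7-epoxy-3-[(4-methoxybenzyloxy)methyl]-7-methyl-1-(triethylsilyloxy)undec-2-en-10-yn-4-yl acetate
Conditions: D-fructose-derived Shi ketone (1,2:4,5-di-O-isopropylidene-β-D-erythro-2,3-hexodiulo-2,6-pyranose, 30 mol%), Oxone (2KHSO5·KHSO4·K2SO4), K2CO3, Bu4NHSO4, MeCN/dimethoxymethane/aq buffer pH 10.5, 0 °C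
Reagents that add atoms: potassium peroxymonosulfate, OOS(=O)(=O)[O-].[K+]
Why: Shi epoxidation is stereospecific, so the (Z)-alkene gives the cis-epoxide, and the spiro transition state of the D-fructose-derived dioxirane should deliver oxygen to the face that gives 1R,10S (same sense as 1-phenylcyclohexene → (R,R)-oxide); the C4=C5 alkene, deactivated by three allylic oxygens, and the alkyne should not react.

**Step 15**
Reactants: 22 (2Z,4S,6R,7S,9R)-9-(tert-butyldimethylsilyloxy)-6,7-epoxy-3-[(4-methoxybenzyloxy)methyl]-7-methyl-1-(triethylsilyloxy)undec-2-en-10-yn-4-yl acetate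
Product: 24 (2Z,4S,6R,7S,9R)-9-(tert-butyldimethylsilyloxy)-6,7-epoxy-3-[(4-methoxybenzyloxy)methyl]-7-methyl-1-(triethylsilyloxy)dodeca-2,10,11-trien-4-yl acetate, via propargylic Mannich base 23 (not isolated)
Conditions: CuI (0.5 equiv), (CH2O)n, Cy2NH, 1,4-dioxane, reflux
Reagents that add atoms: paraformaldehyde (as formaldehyde), C=O
Why: Crabbé homologation (copper-mediated Mannich reaction, then 1,5-hydride transfer from the amine with loss of imine) converts the terminal alkyne into the terminal allene C7=C11=C13; the C8 stereocentre is not involved.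

**Step 16**
Reactants: 24 (2Z,4S,6R,7S,9R)-9-(tert-butyldimethylsilyloxy)-6,7-epoxy-3-[(4-methoxybenzyloxy)methyl]-7-methyl-1-(triethylsilyloxy)dodeca-2,10,11-trien-4-yl acetate
Product: 25 (2Z,4S,6R,7S,9R)-9-(tert-butyldimethylsilyloxy)-6,7-epoxy-1-hydroxy-3-[(4-methoxybenzyloxy)methyl]-7-methyldodeca-2,10,11-trien-4-yl acetate
Conditions: HF·pyridine, pyridine, THF, 0 °C
Reagents that add atoms: none
Why: Buffered fluoride cleaves the primary allylic TES ether much faster than the secondary TBS ether and should spare the epoxide, the allene and the acetate.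

**Step 17**
Reactants: 25 (2Z,4S,6R,7S,9R)-9-(tert-butyldimethylsilyloxy)-6,7-epoxy-1-hydroxy-3-[(4-methoxybenzyloxy)methyl]-7-methyldodeca-2,10,11-trien-4-yl acetate
Product: 26 (2Z,4S,6R,7S,9R)-9-(tert-butyldimethylsilyloxy)-6,7-epoxy-3-[(4-methoxybenzyloxy)methyl]-7-methyl-1-oxododeca-2,10,11-trien-4-yl acetate
Conditions: Dess–Martin periodinane, NaHCO3, CH2Cl2, 0 °C
Reagents that add atoms: none
Why: Dess–Martin oxidation of the allylic alcohol gives the (Z)-enal (C6) without acid or base, so the alkene geometry and the γ-acetate should be preserved.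

**Step 18**
Reactants: 26 (2Z,4S,6R,7S,9R)-9-(tert-butyldimethylsilyloxy)-6,7-epoxy-3-[(4-methoxybenzyloxy)methyl]-7-methyl-1-oxododeca-2,10,11-trien-4-yl acetate
Product: 28 3-acetoxy-8-(tert-butyldimethylsilyloxy)-1,10-epoxy-15-(4-methoxybenzyloxy)germacra-4(Z),11(13)-dien-12,6-olide with all six stereocentres arranged as in the target, via oxaruthenacycle 27 (not isolated)
Conditions: Ru3(CO)12 (10 mol%), CO (10 atm), 1,4-dioxane, 0.002 M, 110 °C
Reagents that add atoms: carbon monoxide, [C-]#[O+]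
Why: Proposed new method: zerovalent ruthenium carbonyl binds the C6 aldehyde and the proximal C7=C11 bond of the terminal allene and couples them oxidatively to an oxaruthenacyclopentane with the exocyclic C11=C13 methylene (27); CO then inserts into the Ru–C11 bond and C–O reductive elimination releases the α-methylene-γ-butyrolactone, so C6–C7, C11–C12 and O–C12 form in one (2+2+1) operation. The closest known reaction type is the Ru3(CO)12-catalysed (or Mo(CO)6-mediated) hetero-Pauson–Khand cyclocarbonylation of tethered allenyl aldehydes, shown so far only for five- and six-membered carbocycles. The ten-membered carbocycle closes by C6–C7 bond formation in a 10-exo mode with respect to both the carbonyl and the allene π bond, and the five-membered lactone closes by the formal (2+2+1) union of C6=O, C7=C11 and CO. C7 is controlled by the adjacent C8 stereocentre: with the C8–C9 bond anti to the forming bond and the bulky silyloxy group outside, away from the metal-bearing C11, attack on the exposed allene face gives 7R; C6 is controlled by the metallacycle, whose two chain-bearing bonds (C6–C5 and C7–C8) should take the trans arrangement that a medium ring, unlike a short tether, can span, giving the trans-fused lactone (6R). The step needs ring closure to win over oligomerisation and the proximal rather than the distal allene bond to react; high dilution, the two cis elements of the chain (cis-epoxide and (Z)-enal) that fold C6 toward C7, and the known proximal-bond preference of this catalyst for allenyl carbonyls should secure both.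

**Step 19**
Reactants: 28 3-acetoxy-8-(tert-butyldimethylsilyloxy)-1,10-epoxy-15-(4-methoxybenzyloxy)germacra-4(Z),11(13)-dien-12,6-olide
Product: 29 3-acetoxy-1,10-epoxy-8-hydroxy-15-(4-methoxybenzyloxy)germacra-4(Z),11(13)-dien-12,6-olide (stereocentres as in the target)
Conditions: Bu4NF, AcOH (1:1), THF, 0 °C → rt
Reagents that add atoms: none
Why: Acetic-acid-buffered fluoride desilylation frees the C8 hydroxyl while keeping the medium non-basic, which should spare the α-methylene lactone, the epoxide and the acetate (no free hydroxyl is near the acetate, so it cannot migrate).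

**Step 20**
Reactants: 29 3-acetoxy-1,10-epoxy-8-hydroxy-15-(4-methoxybenzyloxy)germacra-4(Z),11(13)-dien-12,6-olide; 30 angelic acid [(Z)-2-methylbut-2-enoic acid]
Product: 32 3-acetoxy-8-angeloyloxy-1,10-epoxy-15-(4-methoxybenzyloxy)germacra-4(Z),11(13)-dien-12,6-olide (the 15-O-PMB ether of the target), via mixed anhydride 31 (not isolated)
Conditions: 30, 2,4,6-trichlorobenzoyl chloride, Et3N, toluene, rt; then 29, toluene, 75 °C
Reagents that add atoms: none
Why: Yamaguchi-type esterification through the angelic 2,4,6-trichlorobenzoic mixed anhydride, run without a nucleophilic catalyst, should acylate the C8 hydroxyl with retention at C8 and without (Z)→(E) isomerisation to the tiglate.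

**Step 21**
Reactants: 32 3-acetoxy-8-angeloyloxy-1,10-epoxy-15-(4-methoxybenzyloxy)germacra-4(Z),11(13)-dien-12,6-olide
Product: 33 CNP0162483.1 (target)
Conditions: DDQ, CH2Cl2/pH 7 buffer, 0 °C
Reagents that add atoms: none
Why: Oxidative PMB cleavage under neutral conditions releases the C15 hydroxyl without acid or base, so the neighbouring C3 acetate should not migrate and the epoxide, angelate and α-methylene lactone should survive.

**Compound list**
1 | 3-(trimethylsilyl)prop-2-ynal | C[Si](C)(C)C#CC=O | starting material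
2 | allenylboronic acid pinacol ester | C=C=CB1OC(C)(C)C(C)(C)O1 | starting material
3 | (R)-1-(trimethylsilyl)hexa-1,5-diyn-3-ol | C#CC[C@@H](O)C#C[Si](C)(C)C | intermediate
4 | (R)-3-(tert-butyldimethylsilyloxy)-1-(trimethylsilyl)hexa-1,5-diyne | C#CC[C@@H](O[Si](C)(C)C(C)(C)C)C#C[Si](C)(C)C | intermediate
5 | oxirane | C1CO1 | starting material
6 | lithium acetylide of 4 | [Li]C#CC[C@@H](O[Si](C)(C)C(C)(C)C)C#C[Si](C)(C)C | intermediate (not isolated)
7 | (R)-6-(tert-butyldimethylsilyloxy)-8-(trimethylsilyl)octa-3,7-diyn-1-ol | OCCC#CC[C@@H](O[Si](C)(C)C(C)(C)C)C#C[Si](C)(C)C | intermediate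
8 | alkenylmagnesium bromide alkoxide from syn-methylmagnesiation of 7 | Br[Mg]OCC/C([Mg]Br)=C(/C)C[C@@H](O[Si](C)(C)C(C)(C)C)C#C[Si](C)(C)C | intermediate (not isolated)
9 | (3Z,6R)-6-(tert-butyldimethylsilyloxy)-4-methyl-8-(trimethylsilyl)oct-3-en-7-yn-1-ol | OCC/C=C(/C)C[C@@H](O[Si](C)(C)C(C)(C)C)C#C[Si](C)(C)C | intermediate
10 | (3Z,6R)-6-(tert-butyldimethylsilyloxy)-4-methyloct-3-en-7-yn-1-ol | OCC/C=C(/C)C[C@@H](O[Si](C)(C)C(C)(C)C)C#C | intermediate
11 | (3Z,6R)-6-(tert-butyldimethylsilyloxy)-4-methyloct-3-en-7-ynal | O=CC/C=C(/C)C[C@@H](O[Si](C)(C)C(C)(C)C)C#C | intermediate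
12 | but-2-yne-1,4-diol | OCC#CCO | starting material
13 | 4-(4-methoxybenzyloxy)but-2-yn-1-ol | OCC#CCOCc1ccc(OC)cc1 | intermediate
14 | cyclic sodium alkenylalanate from 13 | [Na+].COCCO[Al-]1(OCCOC)OCC=C1COCc1ccc(OC)cc1 | intermediate (not isolated)
15 | (Z)-3-iodo-4-(4-methoxybenzyloxy)but-2-en-1-ol | OC/C=C(I)/COCc1ccc(OC)cc1 | intermediate
16 | (Z)-triethyl{[3-iodo-4-(4-methoxybenzyloxy)but-2-en-1-yl]oxy}silane | CC[Si](CC)(CC)OC/C=C(I)/COCc1ccc(OC)cc1 | intermediate
17 | alkenylchromium dichloride from 16 | CC[Si](CC)(CC)OC/C=C([Cr](Cl)Cl)/COCc1ccc(OC)cc1 | intermediate (not isolated)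
18 | (2Z,6Z,9R)-9-(tert-butyldimethylsilyloxy)-3-[(4-methoxybenzyloxy)methyl]-7-methyl-1-(triethylsilyloxy)undeca-2,6-dien-10-yn-4-ol, both C4 epimers | CC[Si](CC)(CC)OC/C=C(/COCc1ccc(OC)cc1)C(O)C/C=C(/C)C[C@@H](O[Si](C)(C)C(C)(C)C)C#C | intermediate
19 | (2Z,6Z,9R)-9-(tert-butyldimethylsilyloxy)-3-[(4-methoxybenzyloxy)methyl]-7-methyl-1-(triethylsilyloxy)undeca-2,6-dien-10-yn-4-one | CC[Si](CC)(CC)OC/C=C(/COCc1ccc(OC)cc1)C(=O)C/C=C(/C)C[C@@H](O[Si](C)(C)C(C)(C)C)C#C | intermediate
20 | (2Z,4S,6Z,9R)-9-(tert-butyldimethylsilyloxy)-3-[(4-methoxybenzyloxy)methyl]-7-methyl-1-(triethylsilyloxy)undeca-2,6-dien-10-yn-4-ol | CC[Si](CC)(CC)OC/C=C(/COCc1ccc(OC)cc1)[C@@H](O)C/C=C(/C)C[C@@H](O[Si](C)(C)C(C)(C)C)C#C | intermediate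
21 | (2Z,4S,6Z,9R)-9-(tert-butyldimethylsilyloxy)-3-[(4-methoxybenzyloxy)methyl]-7-methyl-1-(triethylsilyloxy)undeca-2,6-dien-10-yn-4-yl acetate | CC[Si](CC)(CC)OC/C=C(/COCc1ccc(OC)cc1)[C@@H](OC(C)=O)C/C=C(/C)C[C@@H](O[Si](C)(C)C(C)(C)C)C#C | intermediate
22 | (2Z,4S,6R,7S,9R)-9-(tert-butyldimethylsilyloxy)-6,7-epoxy-3-[(4-methoxybenzyloxy)methyl]-7-methyl-1-(triethylsilyloxy)undec-2-en-10-yn-4-yl acetate | CC[Si](CC)(CC)OC/C=C(/COCc1ccc(OC)cc1)[C@@H](OC(C)=O)C[C@H]1O[C@@]1(C)C[C@@H](O[Si](C)(C)C(C)(C)C)C#C | intermediate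
23 | N,N-dicyclohexyl propargylic amine (Mannich base) of 22 | CC[Si](CC)(CC)OC/C=C(/COCc1ccc(OC)cc1)[C@@H](OC(C)=O)C[C@H]1O[C@@]1(C)C[C@@H](O[Si](C)(C)C(C)(C)C)C#CCN(C1CCCCC1)C1CCCCC1 | intermediate (not isolated)
24 | (2Z,4S,6R,7S,9R)-9-(tert-butyldimethylsilyloxy)-6,7-epoxy-3-[(4-methoxybenzyloxy)methyl]-7-methyl-1-(triethylsilyloxy)dodeca-2,10,11-trien-4-yl acetate | CC[Si](CC)(CC)OC/C=C(/COCc1ccc(OC)cc1)[C@@H](OC(C)=O)C[C@H]1O[C@@]1(C)C[C@@H](O[Si](C)(C)C(C)(C)C)C=C=C | intermediate
25 | (2Z,4S,6R,7S,9R)-9-(tert-butyldimethylsilyloxy)-6,7-epoxy-1-hydroxy-3-[(4-methoxybenzyloxy)methyl]-7-methyldodeca-2,10,11-trien-4-yl acetate | OC/C=C(/COCc1ccc(OC)cc1)[C@@H](OC(C)=O)C[C@H]1O[C@@]1(C)C[C@@H](O[Si](C)(C)C(C)(C)C)C=C=C | intermediate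
26 | (2Z,4S,6R,7S,9R)-9-(tert-butyldimethylsilyloxy)-6,7-epoxy-3-[(4-methoxybenzyloxy)methyl]-7-methyl-1-oxododeca-2,10,11-trien-4-yl acetate | O=C/C=C(/COCc1ccc(OC)cc1)[C@@H](OC(C)=O)C[C@H]1O[C@@]1(C)C[C@@H](O[Si](C)(C)C(C)(C)C)C=C=C | intermediate
27 | oxaruthenacyclopentane (Ru bound to O on C6 and to C11) with three CO ligands | C=C1[Ru](=C=O)(=C=O)(=C=O)O[C@@H]2/C=C(/COCc4ccc(OC)cc4)[C@@H](OC(C)=O)C[C@H]3O[C@@]3(C)C[C@@H](O[Si](C)(C)C(C)(C)C)[C@@H]12 | intermediate (not isolated)
28 | 3-acetoxy-8-(tert-butyldimethylsilyloxy)-1,10-epoxy-15-(4-methoxybenzyloxy)germacra-4(Z),11(13)-dien-12,6-olide, stereocentres as in the target | C=C1C(=O)O[C@@H]2/C=C(/COCc4ccc(OC)cc4)[C@@H](OC(C)=O)C[C@H]3O[C@@]3(C)C[C@@H](O[Si](C)(C)C(C)(C)C)[C@@H]12 | intermediate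
29 | 3-acetoxy-1,10-epoxy-8-hydroxy-15-(4-methoxybenzyloxy)germacra-4(Z),11(13)-dien-12,6-olide, stereocentres as in the target | C=C1C(=O)O[C@@H]2/C=C(/COCc4ccc(OC)cc4)[C@@H](OC(C)=O)C[C@H]3O[C@@]3(C)C[C@@H](O)[C@@H]12 | intermediate
30 | angelic acid | C/C=C(/C)C(=O)O | starting material
31 | angelic 2,4,6-trichlorobenzoic anhydride | C/C=C(/C)C(=O)OC(=O)c1c(Cl)cc(Cl)cc1Cl | intermediate (not isolated)
32 | 3-acetoxy-8-angeloyloxy-1,10-epoxy-15-(4-methoxybenzyloxy)germacra-4(Z),11(13)-dien-12,6-olide | C=C1C(=O)O[C@@H]2/C=C(/COCc4ccc(OC)cc4)[C@@H](OC(C)=O)C[C@H]3O[C@@]3(C)C[C@@H](OC(=O)/C(C)=C\C)[C@@H]12 | intermediate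
33 | CNP0162483.1 | C=C1C(=O)O[C@@H]2/C=C(/CO)[C@@H](OC(C)=O)C[C@H]3O[C@@]3(C)C[C@@H](OC(=O)/C(C)=C\C)[C@@H]12 | target

**Step count**
Total: 21 steps. Longest linear sequence: 18 steps (steps 1–6 and 10–21); steps 7–9 form the second branch.

**Steps most likely to fail**

Step 18 (Proposed new method). The ring closure may lose to intermolecular oligomerisation, the allene face may be chosen wrongly, or the allylic acetate may ionise at the metal. The fallback sets out from 24 and comes back at 28, using only known reaction types. One equivalent of bromine (CH2Cl2, −78 °C) adds to the allene to give the 2-bromoallylic bromide F1 (obtained together with its allylic isomer, which leads to the same allylmetal). HF·pyridine/pyridine removes the TES group to give the alcohol F2, and Dess–Martin oxidation gives the aldehyde F3. CrCl2 in THF at high dilution generates the (2-bromoallyl)chromium species, which adds through its γ-carbon C7 to the C6 aldehyde; this Nozaki–Hiyama-type allylation is the ring closure with direct precedent for ten-membered germacranolides and gives the ring-closed bromo homoallylic alcohol F4. Pd(PPh3)4, CO (1 atm) and Et3N in MeCN then close the lactone by carbonylative lactonisation of the alkenyl bromide onto the C6 hydroxyl, giving 28.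

Step 4. Regiocontrol of the carbometalation may be lost (methyl at C1 instead of C10), or conversion may stall. The fallback sets out from 4 and comes back at 9. Lithiation (n-BuLi) and ClCO2Me give the ynoate F5. Me2CuLi (THF, −78 °C, protonation at −78 °C) adds syn to give the (Z)-enoate F6, with the geometry fixed by the carbocupration. i-Bu2AlH reduces it to the allylic alcohol F7 and MnO2 oxidises this to the (Z)-enal F8. Ph3P=CH2 gives the (Z)-1,3-diene F9. 9-BBN, then NaBO3·4H2O, hydroborates only the terminal vinyl group and gives 9.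

Step 15. The trisubstituted epoxide may open, or the acetate may be cleaved, under hot amine and copper iodide. The fallback sets out from 21 and comes back at 24, and changes the order so that the epoxide never meets these conditions. The Crabbé homologation (CuI, (CH2O)n, Cy2NH, dioxane, reflux) is run on 21 to give the allenyl diene F10. The Shi epoxidation of step 14 is then applied to F10, relying on the much higher reactivity of the trisubstituted C1=C10 alkene over the monosubstituted allene toward the dioxirane, to give 24.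

**Further compounds**
F1 | step 18 | (2Z,4S,6R,7S,9R)-11,12-dibromo-9-(tert-butyldimethylsilyloxy)-6,7-epoxy-3-[(4-methoxybenzyloxy)methyl]-7-methyl-1-(triethylsilyloxy)dodeca-2,10-dien-4-yl acetate (C10=C11 geometry undefined) | CC[Si](CC)(CC)OC/C=C(/COCc1ccc(OC)cc1)[C@@H](OC(C)=O)C[C@H]1O[C@@]1(C)C[C@@H](O[Si](C)(C)C(C)(C)C)C=C(Br)CBr
F2 | step 18 | (2Z,4S,6R,7S,9R)-11,12-dibromo-9-(tert-butyldimethylsilyloxy)-6,7-epoxy-1-hydroxy-3-[(4-methoxybenzyloxy)methyl]-7-methyldodeca-2,10-dien-4-yl acetate | OC/C=C(/COCc1ccc(OC)cc1)[C@@H](OC(C)=O)C[C@H]1O[C@@]1(C)C[C@@H](O[Si](C)(C)C(C)(C)C)C=C(Br)CBr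
F3 | step 18 | (2Z,4S,6R,7S,9R)-11,12-dibromo-9-(tert-butyldimethylsilyloxy)-6,7-epoxy-3-[(4-methoxybenzyloxy)methyl]-7-methyl-1-oxododeca-2,10-dien-4-yl acetate | O=C/C=C(/COCc1ccc(OC)cc1)[C@@H](OC(C)=O)C[C@H]1O[C@@]1(C)C[C@@H](O[Si](C)(C)C(C)(C)C)C=C(Br)CBr
F4 | step 18 | ten-membered 6-hydroxy-7-(1-bromovinyl) carbocycle (3-acetoxy, 8-silyloxy, 1,10-epoxy, 15-PMB ether), stereocentres as in 28 | O[C@@H]2/C=C(/COCc4ccc(OC)cc4)[C@@H](OC(C)=O)C[C@H]3O[C@@]3(C)C[C@@H](O[Si](C)(C)C(C)(C)C)[C@H]2C(Br)=C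
F5 | step 4 | methyl (R)-5-(tert-butyldimethylsilyloxy)-7-(trimethylsilyl)hepta-2,6-diynoate | COC(=O)C#CC[C@@H](O[Si](C)(C)C(C)(C)C)C#C[Si](C)(C)C
F6 | step 4 | methyl (2Z,5R)-5-(tert-butyldimethylsilyloxy)-3-methyl-7-(trimethylsilyl)hept-2-en-6-ynoate | COC(=O)/C=C(/C)C[C@@H](O[Si](C)(C)C(C)(C)C)C#C[Si](C)(C)C
F7 | step 4 | (2Z,5R)-5-(tert-butyldimethylsilyloxy)-3-methyl-7-(trimethylsilyl)hept-2-en-6-yn-1-ol | OC/C=C(/C)C[C@@H](O[Si](C)(C)C(C)(C)C)C#C[Si](C)(C)C
F8 | step 4 | (2Z,5R)-5-(tert-butyldimethylsilyloxy)-3-methyl-7-(trimethylsilyl)hept-2-en-6-ynal | O=C/C=C(/C)C[C@@H](O[Si](C)(C)C(C)(C)C)C#C[Si](C)(C)C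
F9 | step 4 | (3Z,6R)-6-(tert-butyldimethylsilyloxy)-4-methyl-8-(trimethylsilyl)octa-1,3-dien-7-yne | C=C/C=C(/C)C[C@@H](O[Si](C)(C)C(C)(C)C)C#C[Si](C)(C)C
F10 | step 15 | (2Z,4S,6Z,9R)-9-(tert-butyldimethylsilyloxy)-3-[(4-methoxybenzyloxy)methyl]-7-methyl-1-(triethylsilyloxy)dodeca-2,6,10,11-tetraen-4-yl acetate | CC[Si](CC)(CC)OC/C=C(/COCc1ccc(OC)cc1)[C@@H](OC(C)=O)C/C=C(/C)C[C@@H](O[Si](C)(C)C(C)(C)C)C=C=C
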